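## The problem

Target 25 (CNP0268151.1) is an isoflavanone. A 5,7-dihydroxylated ring A is fused to the chroman-4-one ring C, C3 carries ring B, and ring B is annulated at C2'/C3' by a 2,2-dimethyl-2H-pyran (ring D) whose oxygen sits on C2'.

- **Stereochemistry.** The only stereocentre is C3 (S). It is benzylic and α to the C4 ketone, so it enolises easily. No second stereocentre exists to relay from, so C3 must be set by an external controller.
- **Oxidation level.** C3 should spend as much of the synthesis as possible with C4 not a carbonyl.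
- **Sensitive groups.** The chromene double bond of ring D rules out hydrogenolysis and strong electrophiles. The three phenols (5-OH peri to the ketone, 7-OH, 4'-OH) need protection that comes off without base.
- **Ring D regiochemistry.** The pyran oxygen must end up on C2' and not on C4', which calls for an unambiguous chromene construction on a 2,4-dioxygenated arylacetic unit.
- **Enabling feature.** O1 links the sp3 carbon C2 to the aromatic carbon C8a, and C8a, C5 and C7 are mutually meta. A ring A derived from 1 therefore carries its halogen exactly where O1 must be attached, and ring C can be closed by aryl C–O bond formation after C3 has been fixed in an acyclic aldol.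

## Retrosynthesis

**25 ⇒ 24 ⇒ 23 ⇒ 22 (no skeletal bonds).** 25 comes from its tris(methoxymethyl) ether 24 by cleaving three acetal C–O bonds, 24 from carbinol 23 by oxidation at C4, and 23 from silyl ether 22 by Si–O cleavage. Unmasking the phenols earlier is rejected because a free C4 carbinol on a tri-oxygenated ring A would ionise under the acid the acetals need. Carrying the ketone earlier is rejected because C3 becomes enolisable only from 24 on, that is, for two steps. The forward steps asked for are a desilylation, a buffered oxidation and a mild protic acetal cleavage.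

**22 ⇒ 21 (cut O1–C8a, key step).** The neighbouring cut O1–C2 would need a free C8a phenol, so one of three ring A oxygens would have to be told apart from the other two. Closure at the ketone level by conjugate addition would create C3 by uncontrolled protonation. The aryl C–O cut needs no differentiation, because the bromine of 21 marks C8a, and it leaves an acyclic precursor with one free primary hydroxyl. The forward reaction must be a Pd-catalysed intramolecular aryl etherification that tolerates a silyl ether, three acetals and the chromene, and that favours C–O reductive elimination over β-hydride elimination.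

**21 ⇒ 20 ⇒ 19 ⇒ 16 + 4 (cut C3–C4).** An auxiliary-controlled syn aldol between imide 16 and aldehyde 4 sets C3. The C4 hydroxyl of 19 is a temporary stereocentre; it is silylated (20) and the auxiliary is removed reductively to give 21. Alkylating the same enolate with a benzylic halide would arrive at the isoflavan level and require a later benzylic oxidation beside the chromene. Acylation would give a doubly activated, configurationally fragile β-keto imide. The aldol divides the molecule into two fragments of similar size. It must add syn to a di-ortho-substituted, electron-rich aldehyde, and the (R)-auxiliary 14 is needed because its sense of induction maps onto 3S in 25.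

**4 ⇒ 3 ⇒ 1 (cut the formyl C–C bond).** Electrophilic formylation of 1 is directed para to one hydroxyl and ortho to the other, next to bromine, giving 3, which is then protected to 4. Protection first is not viable: electrophilic formylation conditions would strip the acetals, and deprotonation would go between the two oxygens.

**16 ⇒ 13 + 14; 13 ⇒ 12 (cut the acyl C–N bond).** Standard acylation of 14 by acid 13, itself from ester 12 by saponification.

**12 ⇒ 10 ⇒ 8 + 9 (ring D).** The C4a–C4 bond and the O–CMe2 bond of the chromene come from a thermal rearrangement of aryl propargyl ether 10 through allenylphenol 11. Ether 10 comes from phenol 8 and chloride 9. The other ortho position of the ether oxygen carries the side chain, so carbon can only be delivered to the position between the two oxygens, which gives the required fusion with oxygen on C2'. Condensing a free resorcinol with an enal would leave two oxygens and two nucleophilic carbons in competition.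

**8 ⇒ 7 ⇒ 6 ⇒ 5 (telling the phenols apart).** Only the ortho hydroxyl of 5 can reach the carboxyl, so lactonisation gives 6. The remaining hydroxyl is protected (7), and methanolysis releases the ortho phenol and the ester together in 8.

## Roads not taken

**Alternative 1: aryne annulation for ring D.**
- Cut: the C2'–O and C3'–C bonds of ring D.
- Forward key step: CsF-induced elimination from silylaryl triflate A2 gives an aryne across C2'/C3'. The enal A3 adds across its C=O, the strained four-membered adduct opens to a dienone, and oxa-6π electrocyclisation gives chromene A1.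
- Merits: ring D is built at ambient temperature, with no 180 °C rearrangement and no lactone detour. The regiochemistry is electronically matched, since the oxygen nucleophile attacks the aryne carbon remote from the alkoxy group (C2').
- Weak points: A2 is a 1,2,3,4-tetrasubstituted arene that itself needs several steps. A1 still lacks ring A, ring C and C3, and its silyloxyethyl arm must be deprotected and oxidised twice to reach the level of 13.
- Comparison: this road is milder than step 7 and simpler in phenol differentiation. Against that, the chosen plan uses cheaper materials and a rearrangement with only one place to go. It also puts the key step on the hard part of the target (C3 and ring C), which this road leaves open.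

**Alternative 2: carbene C–H insertion for ring C.**
- Cut: C2–C3.
- Forward key step: diazoketone A5 gives a carbene at C3 on a chiral catalyst of the Rh2(PTTL)4 type, used as whichever enantiomer leads to 3S. The carbene inserts into a C–H bond of an ortho methoxy group of ring A, closing ring C and in principle setting C3, to give A4.
- Merits: ring C and the stereocentre in one catalytic step at the ketone level, with no auxiliary and no redox adjustment. On paper this is the shortest route.
- Weak points:
  - The six-membered insertion into a methyl C–H bond competes with attack on the methoxy oxygen (oxonium ylide and methyl shift), addition to the chromene alkene or the electron-rich rings, and Wolff rearrangement.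
  - Enantioselective insertion for this diaryl diazoketone class lacks close precedent, so the step would be a method-development problem.
  - C3 is born α to the ketone beside a Lewis-acidic metal, so any induced purity is at risk at once.
  - The remaining 5-methoxy group needs a boron or aluminium halide at the end, harsher than acetal cleavage for a labile C3 and an acid-sensitive chromene.
- Comparison: better in step count and atom economy. The chosen plan offers established reaction classes throughout, a predictable sense of induction, and a C3 that is not enolisable until the last two steps.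

**Alternative 3: aryne insertion into an arylacrylic acid.**
- Cut: O1–C8a and C4–C4a together, then O1–C2.
- Forward key step: CsF releases the aryne from A7. The carboxylate of acid A8 adds through oxygen, the aryl anion attacks the acyl carbon (formal insertion into the C–O bond), and the resulting ortho-hydroxyaryl vinyl ketone closes by oxa-Michael addition to A6.
- Merits: two ring A bonds and ring C in one flask, with regiochemistry matched by the 3-alkoxy group. A6 is the racemate of 24, so only a deprotection would remain.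
- Weak points: C3 arises by protonation of an enolate with no chiral information, so A6 is racemic. A resolution or an asymmetric protonation would be needed, and neither is established for isoflavanones. The aryne may also engage the chromene alkene, and A7 takes several steps.
- Comparison: for racemic material this road is clearly shorter and would be preferred. The chosen plan spends roughly a dozen more steps to buy control of C3.

Key step: step 13

Assumption: 14, its enantiomer, MOMCl and the biarylphosphine are bought; the descriptor at the carbon that becomes C3 changes along the route (R in 19 and 20, S from 21 on) only because its neighbours change CIP rank, the spatial arrangement staying the same.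

## Steps

Step 1
Reactants: 1 5-bromobenzene-1,3-diol
Product: 3 2-bromo-4,6-dihydroxybenzaldehyde, via aryl iminium chloride 2 (not isolated)
Conditions: POCl3, DMF, MeCN, 0 °C to rt; then H2O, 50 °C
Reagents that add atoms: N,N-dimethylformamide, CN(C)C=O; water, O
Why: Vilsmeier–Haack formylation of a resorcinol; attack is expected para to one hydroxyl and ortho to the other (the two such positions of 1 are equivalent), as with orcinol, and not at the more hindered carbon between the hydroxyls; warm water hydrolyses 2.

Step 2
Reactants: 3 2-bromo-4,6-dihydroxybenzaldehyde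
Product: 4 2-bromo-4,6-bis(methoxymethoxy)benzaldehyde
Conditions: MOMCl (3 equiv), iPr2NEt, CH2Cl2, 0 °C to reflux
Reagents that add atoms: chloromethyl methyl ether, COCCl
Why: O-alkylation of both phenols (Williamson-type acetal formation); excess reagent and warming are used because the hydroxyl ortho to the aldehyde is hydrogen-bonded.

Step 3
Reactants: 5 2-(2,4-dihydroxyphenyl)acetic acid
Product: 6 6-hydroxy-1-benzofuran-2(3H)-one
Conditions: p-TsOH·H2O (cat.), toluene, reflux, Dean–Stark
Reagents that add atoms: none
Why: Acid-catalysed intramolecular Fischer esterification; only the ortho hydroxyl can reach the carboxyl (five-membered lactone), which distinguishes it from the para hydroxyl.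

Step 4
Reactants: 6 6-hydroxy-1-benzofuran-2(3H)-one
Product: 7 6-(methoxymethoxy)-1-benzofuran-2(3H)-one
Conditions: MOMCl, iPr2NEt, CH2Cl2, 0 °C
Reagents that add atoms: chloromethyl methyl ether, COCCl
Why: Standard phenol acetalisation; the tertiary amine allows fast O–H transfer from the phenol but should neither open the lactone nor deprotonate its CH2 at a useful rate at 0 °C.

Step 5
Reactants: 7 6-(methoxymethoxy)-1-benzofuran-2(3H)-one
Product: 8 methyl 2-[2-hydroxy-4-(methoxymethoxy)phenyl]acetate
Conditions: K2CO3 (0.1 equiv), MeOH, 0 °C to rt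
Reagents that add atoms: methanol, CO
Why: Base-catalysed methanolysis (transesterification) of an aryl ester lactone, driven by the phenoxide leaving group; it frees exactly the phenol that becomes the pyran oxygen.

Step 6
Reactants: 8 methyl 2-[2-hydroxy-4-(methoxymethoxy)phenyl]acetate; 9 3-chloro-3-methylbut-1-yne
Product: 10 methyl 2-[4-(methoxymethoxy)-2-(2-methylbut-3-yn-2-yloxy)phenyl]acetate
Conditions: CuCl2·2H2O (cat.), DBU, MeCN, 0 °C
Reagents that add atoms: none
Why: CuCl2-catalysed propargylic etherification of a phenol with a tertiary propargylic chloride (the metal-bound alkyne ionises to an allenylidene-type electrophile that the phenoxide captures at the tertiary carbon), the standard entry to 1,1-dimethylpropargyl aryl ethers.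

Step 7
Reactants: 10 methyl 2-[4-(methoxymethoxy)-2-(2-methylbut-3-yn-2-yloxy)phenyl]acetate
Product: 12 methyl 2-[5-(methoxymethoxy)-2,2-dimethyl-2H-chromen-8-yl]acetate, via ortho-allenylphenol 11 (not isolated)
Conditions: N,N-diethylaniline, 180 °C
Reagents that add atoms: none
Why: Aryl propargyl Claisen rearrangement, tautomerisation to 11, 1,5-hydrogen shift and oxa-6π electrocyclisation, the usual thermal route to 2,2-dimethyl-2H-chromenes; the other ortho carbon of the ether oxygen bears the side chain, so carbon is delivered only between the two oxygens.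

Step 8
Reactants: 12 methyl 2-[5-(methoxymethoxy)-2,2-dimethyl-2H-chromen-8-yl]acetate
Product: 13 2-[5-(methoxymethoxy)-2,2-dimethyl-2H-chromen-8-yl]acetic acid
Conditions: LiOH·H2O, THF/H2O, rt; then 1 M HCl to pH 4, 0 °C
Reagents that add atoms: lithium hydroxide, [Li+].[OH-]
Why: Ester saponification; the acetal and the chromene are stable to LiOH, and the brief cold acidification to pH 4 is too mild to cleave an aryl methoxymethyl ether.

Step 9
Reactants: 13 2-[5-(methoxymethoxy)-2,2-dimethyl-2H-chromen-8-yl]acetic acid; 14 (4R)-4-benzyl-1,3-oxazolidin-2-one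
Product: 16 (4R)-4-benzyl-3-{[5-(methoxymethoxy)-2,2-dimethyl-2H-chromen-8-yl]acetyl}-1,3-oxazolidin-2-one, via mixed pivalic anhydride 15 (not isolated)
Conditions: PivCl, Et3N, THF, −20 °C; then 14, LiCl, −20 °C to rt
Reagents that add atoms: none
Why: N-acylation of an oxazolidinone through a mixed pivalic anhydride with LiCl/Et3N activation; the hindered pivaloyl carbonyl directs attack to the arylacetyl carbonyl.

Step 10
Reactants: 16 (4R)-4-benzyl-3-{[5-(methoxymethoxy)-2,2-dimethyl-2H-chromen-8-yl]acetyl}-1,3-oxazolidin-2-one; 4 2-bromo-4,6-bis(methoxymethoxy)benzaldehyde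
Product: 19 (4R)-4-benzyl-3-{(2R,3R)-3-[2-bromo-4,6-bis(methoxymethoxy)phenyl]-3-hydroxy-2-[5-(methoxymethoxy)-2,2-dimethyl-2H-chromen-8-yl]propanoyl}-1,3-oxazolidin-2-one, via dibutylboron Z-enolate 17 (not isolated), via dibutylboron aldolate 18 (not isolated)
Conditions: Bu2BOTf, iPr2NEt, CH2Cl2, −78 to 0 °C; then 4, −78 to 0 °C; then pH 7 buffer, MeOH, 30% aq. H2O2, 0 °C
Reagents that add atoms: none
Why: Evans boron syn-aldol addition: soft enolisation gives Z-enolate 17, which reacts through a chair (Zimmerman–Traxler) transition state with the auxiliary carbonyl turned away from the enolate oxygen, so the aldehyde adds to the enolate face opposite the benzyl group. With the (R)-auxiliary this sets C2 (the future C3) as R and the carbinol carbon as R (syn); oxidative work-up releases 19 from 18.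

Step 11
Reactants: 19 (4R)-4-benzyl-3-{(2R,3R)-3-[2-bromo-4,6-bis(methoxymethoxy)phenyl]-3-hydroxy-2-[5-(methoxymethoxy)-2,2-dimethyl-2H-chromen-8-yl]propanoyl}-1,3-oxazolidin-2-one
Product: 20 (4R)-4-benzyl-3-{(2R,3R)-3-[2-bromo-4,6-bis(methoxymethoxy)phenyl]-3-{[tert-butyl(dimethyl)silyl]oxy}-2-[5-(methoxymethoxy)-2,2-dimethyl-2H-chromen-8-yl]propanoyl}-1,3-oxazolidin-2-one
Conditions: TBSOTf, 2,6-lutidine, CH2Cl2, −78 to 0 °C
Reagents that add atoms: tert-butyldimethylsilyl trifluoromethanesulfonate, CC(C)(C)[Si](C)(C)OS(=O)(=O)C(F)(F)F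
Why: Silylation of a hindered secondary alcohol with a silyl triflate and a non-nucleophilic base; the medium is not basic enough for retro-aldol cleavage and no stereocentre is touched.

Step 12
Reactants: 20 (4R)-4-benzyl-3-{(2R,3R)-3-[2-bromo-4,6-bis(methoxymethoxy)phenyl]-3-{[tert-butyl(dimethyl)silyl]oxy}-2-[5-(methoxymethoxy)-2,2-dimethyl-2H-chromen-8-yl]propanoyl}-1,3-oxazolidin-2-one
Product: 21 (2S,3R)-3-[2-bromo-4,6-bis(methoxymethoxy)phenyl]-3-{[tert-butyl(dimethyl)silyl]oxy}-2-[5-(methoxymethoxy)-2,2-dimethyl-2H-chromen-8-yl]propan-1-ol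
Conditions: LiBH4, THF, 0 °C to rt
Reagents that add atoms: none
Why: Reductive removal of the oxazolidinone auxiliary by hydride attack at the exocyclic carbonyl, giving the primary alcohol and returning 14; LiBH4 is not basic enough to epimerise the α-aryl centre.

Step 13
Reactants: 21 (2S,3R)-3-[2-bromo-4,6-bis(methoxymethoxy)phenyl]-3-{[tert-butyl(dimethyl)silyl]oxy}-2-[5-(methoxymethoxy)-2,2-dimethyl-2H-chromen-8-yl]propan-1-ol
Product: 22 tert-butyl({(3S,4R)-5,7-bis(methoxymethoxy)-3-[5-(methoxymethoxy)-2,2-dimethyl-2H-chromen-8-yl]-3,4-dihydro-2H-chromen-4-yl}oxy)dimethylsilane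
Conditions: Pd(OAc)2 (5 mol %), 2-(di-tert-butylphosphino)-1,1'-binaphthyl (6 mol %), Cs2CO3, toluene, 70 °C
Reagents that add atoms: none
Why: Pd(OAc)2 is reduced in the flask to a phosphine-ligated zerovalent palladium species, which adds oxidatively to the C8a–Br bond of 21 to give ArPd(L)Br (divalent palladium); Cs2CO3 then replaces bromide by the primary C2 alkoxide, and C–O reductive elimination from the resulting ArPd(L)OR chelate forges O1–C8a and regenerates the catalyst. The closest known reaction type is the Pd-catalysed intramolecular etherification of 3-(2-bromoaryl)propan-1-ols to chromans with di-tert-butylbiarylphosphines and Cs2CO3 in toluene. Ring C closes as a six-membered ring by reductive elimination from a seven-membered palladacycle, formally a 6-exo closure of oxygen onto the ipso carbon. No stereocentre is formed and no bond to C3 or C4 is touched, so the (3S,4R) array from step 10 is carried into 22 unchanged (trans). The selectivity needed is reductive elimination over β-hydride elimination from the alkoxide, which the bulky di-tert-butylphosphino group secures by accelerating C–O bond formation; the C–Br bond is meta to both ether donors, so oxidative addition is not slowed electronically. Chemoselectivity comes from the substrate: only the primary hydroxyl is free, the silylated C4 oxygen could in any case close only a four-membered ring, and with C4 at the carbinol level C3 bears no acidic hydrogen for Cs2CO3 to remove.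

Step 14
Reactants: 22 tert-butyl({(3S,4R)-5,7-bis(methoxymethoxy)-3-[5-(methoxymethoxy)-2,2-dimethyl-2H-chromen-8-yl]-3,4-dihydro-2H-chromen-4-yl}oxy)dimethylsilane
Product: 23 (3S,4R)-5,7-bis(methoxymethoxy)-3-[5-(methoxymethoxy)-2,2-dimethyl-2H-chromen-8-yl]-3,4-dihydro-2H-chromen-4-ol
Conditions: TBAF, THF, 0 to 40 °C
Reagents that add atoms: none
Why: Fluoride-induced Si–O cleavage; the basic medium suits the acid-labile benzylic carbinol on the tri-oxygenated ring A, and C3 has no acidic hydrogen at this oxidation level.

Step 15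
Reactants: 23 (3S,4R)-5,7-bis(methoxymethoxy)-3-[5-(methoxymethoxy)-2,2-dimethyl-2H-chromen-8-yl]-3,4-dihydro-2H-chromen-4-ol
Product: 24 (3S)-5,7-bis(methoxymethoxy)-3-[5-(methoxymethoxy)-2,2-dimethyl-2H-chromen-8-yl]-2,3-dihydro-4H-chromen-4-one
Conditions: Dess–Martin periodinane, NaHCO3, CH2Cl2, 0 °C to rt
Reagents that add atoms: none
Why: Dess–Martin oxidation of a secondary benzylic alcohol under buffered, near-neutral conditions; it erases the temporary C4 stereocentre, and NaHCO3 keeps the now enolisable C3 from epimerising.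

Step 16
Reactants: 24 (3S)-5,7-bis(methoxymethoxy)-3-[5-(methoxymethoxy)-2,2-dimethyl-2H-chromen-8-yl]-2,3-dihydro-4H-chromen-4-one
Product: 25 (3S)-5,7-dihydroxy-3-(5-hydroxy-2,2-dimethyl-2H-chromen-8-yl)-2,3-dihydro-4H-chromen-4-one
Conditions: 3 M aq. HCl, MeOH, 40 °C
Reagents that add atoms: none
Why: Acid-catalysed acetal exchange of the three aryl methoxymethyl ethers with methanol (the 5-ether, peri to the ketone, first); protic acid is chosen because isoflavanones epimerise at C3 far more readily under base, and the low temperature spares C3 and the chromene.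

## Compound list

1 | 5-bromobenzene-1,3-diol | Oc1cc(O)cc(Br)c1 | starting material
2 | (2-bromo-4,6-dihydroxybenzylidene)dimethyliminium chloride | C[N+](C)=Cc1c(O)cc(O)cc1Br.[Cl-] | intermediate
3 | 2-bromo-4,6-dihydroxybenzaldehyde | O=Cc1c(O)cc(O)cc1Br | intermediate
4 | 2-bromo-4,6-bis(methoxymethoxy)benzaldehyde | O=Cc1c(OCOC)cc(OCOC)cc1Br | intermediate
5 | 2-(2,4-dihydroxyphenyl)acetic acid | OC(=O)Cc1ccc(O)cc1O | starting material
6 | 6-hydroxy-1-benzofuran-2(3H)-one | O=C1Cc2ccc(O)cc2O1 | intermediate
7 | 6-(methoxymethoxy)-1-benzofuran-2(3H)-one | O=C1Cc2ccc(OCOC)cc2O1 | intermediate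
8 | methyl 2-[2-hydroxy-4-(methoxymethoxy)phenyl]acetate | COC(=O)Cc1ccc(OCOC)cc1O | intermediate
9 | 3-chloro-3-methylbut-1-yne | CC(C)(Cl)C#C | starting material
10 | methyl 2-[4-(methoxymethoxy)-2-(2-methylbut-3-yn-2-yloxy)phenyl]acetate | COC(=O)Cc1ccc(OCOC)cc1OC(C)(C)C#C | intermediate
11 | methyl 2-[2-hydroxy-4-(methoxymethoxy)-3-(3-methylbuta-1,2-dien-1-yl)phenyl]acetate | COC(=O)Cc1ccc(OCOC)c(C=C=C(C)C)c1O | intermediate
12 | methyl 2-[5-(methoxymethoxy)-2,2-dimethyl-2H-chromen-8-yl]acetate | COC(=O)Cc1ccc(OCOC)c2C=CC(C)(C)Oc12 | intermediate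
13 | 2-[5-(methoxymethoxy)-2,2-dimethyl-2H-chromen-8-yl]acetic acid | OC(=O)Cc1ccc(OCOC)c2C=CC(C)(C)Oc12 | intermediate
14 | (4R)-4-benzyl-1,3-oxazolidin-2-one | O=C1N[C@H](Cc2ccccc2)CO1 | starting material
15 | 2-[5-(methoxymethoxy)-2,2-dimethyl-2H-chromen-8-yl]acetic 2,2-dimethylpropanoic anhydride | CC(C)(C)C(=O)OC(=O)Cc1ccc(OCOC)c2C=CC(C)(C)Oc12 | intermediate
16 | (4R)-4-benzyl-3-{[5-(methoxymethoxy)-2,2-dimethyl-2H-chromen-8-yl]acetyl}-1,3-oxazolidin-2-one | O=C(Cc1ccc(OCOC)c2C=CC(C)(C)Oc12)N1C(=O)OC[C@H]1Cc1ccccc1 | intermediate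
17 | dibutylboron (Z)-enolate of 16 | CCCCB(CCCC)O/C(=C\c1ccc(OCOC)c2C=CC(C)(C)Oc12)N1C(=O)OC[C@H]1Cc1ccccc1 | intermediate
18 | O-dibutylboryl aldolate of 19 | CC1(C)C=Cc2c(OCOC)ccc([C@H]([C@@H](OB(CCCC)CCCC)c3c(Br)cc(OCOC)cc3OCOC)C(=O)N3C(=O)OC[C@H]3Cc3ccccc3)c2O1 | intermediate
19 | (4R)-4-benzyl-3-{(2R,3R)-3-[2-bromo-4,6-bis(methoxymethoxy)phenyl]-3-hydroxy-2-[5-(methoxymethoxy)-2,2-dimethyl-2H-chromen-8-yl]propanoyl}-1,3-oxazolidin-2-one | CC1(C)C=Cc2c(OCOC)ccc([C@H]([C@@H](O)c3c(Br)cc(OCOC)cc3OCOC)C(=O)N3C(=O)OC[C@H]3Cc3ccccc3)c2O1 | intermediate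
20 | (4R)-4-benzyl-3-{(2R,3R)-3-[2-bromo-4,6-bis(methoxymethoxy)phenyl]-3-{[tert-butyl(dimethyl)silyl]oxy}-2-[5-(methoxymethoxy)-2,2-dimethyl-2H-chromen-8-yl]propanoyl}-1,3-oxazolidin-2-one | CC1(C)C=Cc2c(OCOC)ccc([C@H]([C@@H](O[Si](C)(C)C(C)(C)C)c3c(Br)cc(OCOC)cc3OCOC)C(=O)N3C(=O)OC[C@H]3Cc3ccccc3)c2O1 | intermediate
21 | (2S,3R)-3-[2-bromo-4,6-bis(methoxymethoxy)phenyl]-3-{[tert-butyl(dimethyl)silyl]oxy}-2-[5-(methoxymethoxy)-2,2-dimethyl-2H-chromen-8-yl]propan-1-ol | CC1(C)C=Cc2c(OCOC)ccc([C@H]([C@@H](O[Si](C)(C)C(C)(C)C)c3c(Br)cc(OCOC)cc3OCOC)CO)c2O1 | intermediate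
22 | tert-butyl({(3S,4R)-5,7-bis(methoxymethoxy)-3-[5-(methoxymethoxy)-2,2-dimethyl-2H-chromen-8-yl]-3,4-dihydro-2H-chromen-4-yl}oxy)dimethylsilane | CC1(C)C=Cc2c(OCOC)ccc([C@H]3COc4cc(OCOC)cc(OCOC)c4[C@@H]3O[Si](C)(C)C(C)(C)C)c2O1 | intermediate
23 | (3S,4R)-5,7-bis(methoxymethoxy)-3-[5-(methoxymethoxy)-2,2-dimethyl-2H-chromen-8-yl]-3,4-dihydro-2H-chromen-4-ol | CC1(C)C=Cc2c(OCOC)ccc([C@H]3COc4cc(OCOC)cc(OCOC)c4[C@@H]3O)c2O1 | intermediate
24 | (3S)-5,7-bis(methoxymethoxy)-3-[5-(methoxymethoxy)-2,2-dimethyl-2H-chromen-8-yl]-2,3-dihydro-4H-chromen-4-one | CC1(C)C=Cc2c(OCOC)ccc([C@H]3COc4cc(OCOC)cc(OCOC)c4C3=O)c2O1 | intermediate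
25 | (3S)-5,7-dihydroxy-3-(5-hydroxy-2,2-dimethyl-2H-chromen-8-yl)-2,3-dihydro-4H-chromen-4-one | CC1(C)C=Cc2c(O)ccc([C@H]3COc4cc(O)cc(O)c4C3=O)c2O1 | target

## Step count and least certain steps

Total: 16 steps. Longest linear sequence: 14 steps (5 to 25, steps 3–16). The aldehyde branch (steps 1–2) joins at step 10.

**Step 13 (key step).**
- Most likely failures: β-hydride elimination from ArPd(L)OR outrunning C–O reductive elimination (net debromination and oxidation of the primary alcohol); slow oxidative addition beside the bulky silyloxy-bearing carbon; migration of the silyl group from O4 to the primary oxygen under Cs2CO3 at 70 °C.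
- Fallback, from 21 back to 22, forming O1–C2 instead of O1–C8a: Miyaura borylation of the bromide (B2pin2, Pd(dppf)Cl2, KOAc, dioxane, 80 °C; no alkoxide is generated under KOAc) would give the aryl pinacol boronate F1. Oxidation (NaBO3·4H2O, THF/H2O, rt) would give the phenol F2. Mitsunobu cyclisation of the phenol onto the primary carbinol (PPh3, DIAD, THF, 0 °C), an established chroman closure, returns to 22. C2 is a methylene, so no stereocentre is affected.

**Step 10.**
- Most likely failures: incomplete addition of the boron enolate to the di-ortho-substituted, electron-rich aldehyde, and reversal of the aldolate (retro-aldol) on work-up, favoured by the stabilised α-aryl enolate.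
- Fallback, from 13, rejoining at 24: acid 13 would be coupled through 15 with (4S)-4-benzyl-1,3-oxazolidin-2-one to the enantiomeric imide F3. The MgCl2-catalysed direct aldol with 4 (MgCl2 cat., Et3N, TMSCl, EtOAc, rt) is expected to give the anti adduct as its trimethylsilyl ether F4, with silylation pulling the equilibrium forward. The MgCl2-derived chelated enolate is attacked on the face opposite to that used by the boron enolate, which is why the auxiliary is inverted to reach the same C3 configuration. Citric acid in MeOH would give the anti aldol F5, TBSOTf/2,6-lutidine the silyl ether F6, LiBH4 the primary alcohol F7, the conditions of step 13 the cis chroman silyl ether F8, and TBAF the cis carbinol F9. Dess–Martin oxidation then converges on 24, because C4 is erased.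

**Step 12.**
- Most likely failure: hydride attack at the ring carbonyl of the auxiliary (endocyclic opening), because the exocyclic carbonyl is shielded by the α-aryl and β-silyloxy groups.
- Fallback, from 19 back to 21: reduction of the free hydroxy imide 19 (LiBH4, THF, 0 °C), where the neighbouring alkoxide directs hydride to the exocyclic carbonyl, would give the diol F10. Double silylation (TBSOTf, 2,6-lutidine) would give the bis-silyl ether F11. Selective cleavage of the primary silyl ether (HF·pyridine, pyridine, THF, 0 °C) returns to 21.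

**Step 16.**
- Most likely failures: erosion of configuration at C3 by acid-catalysed enolisation during the slower cleavage of the 7- and 4'-ethers, and addition of methanol across the chromene double bond.
- Fallback, from 24 to 25, replacing protic acetal hydrolysis by silyl transfer and fluoride: TESOTf with 2,2'-bipyridyl (CH2Cl2, 0 °C) converts aryl methoxymethyl ethers into aryl silyl ethers and would give the tris(triethylsilyl) ether F12. Buffered HF·pyridine (pyridine, THF, 0 °C) would then release 25 without a protic acid or a base strong enough to enolise C3.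

**Step 7.**
- Most likely failures: migration of the propargyl unit onto the substituted ortho carbon followed by further shifts, or decomposition at 180 °C.
- Fallback, from 8 to 12, building ring D by condensation instead of rearrangement: phenol 8 with 3-methylbut-2-enal and PhB(OH)2 (AcOH cat., toluene, reflux with removal of water) would form the benzodioxaborin F13 at the only free ortho carbon. On continued heating F13 fragments to an ortho-quinone methide that electrocyclises to 12.

## Further compounds

F1 | step 13 | (2S,3R)-3-[4,6-bis(methoxymethoxy)-2-(4,4,5,5-tetramethyl-1,3,2-dioxaborolan-2-yl)phenyl]-3-{[tert-butyl(dimethyl)silyl]oxy}-2-[5-(methoxymethoxy)-2,2-dimethyl-2H-chromen-8-yl]propan-1-ol | CC1(C)C=Cc2c(OCOC)ccc([C@H]([C@@H](O[Si](C)(C)C(C)(C)C)c3c(B4OC(C)(C)C(C)(C)O4)cc(OCOC)cc3OCOC)CO)c2O1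
F2 | step 13 | (2S,3R)-3-{[tert-butyl(dimethyl)silyl]oxy}-3-[2-hydroxy-4,6-bis(methoxymethoxy)phenyl]-2-[5-(methoxymethoxy)-2,2-dimethyl-2H-chromen-8-yl]propan-1-ol | CC1(C)C=Cc2c(OCOC)ccc([C@H]([C@@H](O[Si](C)(C)C(C)(C)C)c3c(O)cc(OCOC)cc3OCOC)CO)c2O1
F3 | step 10 | (4S)-4-benzyl-3-{[5-(methoxymethoxy)-2,2-dimethyl-2H-chromen-8-yl]acetyl}-1,3-oxazolidin-2-one | O=C(Cc1ccc(OCOC)c2C=CC(C)(C)Oc12)N1C(=O)OC[C@@H]1Cc1ccccc1
F4 | step 10 | (4S)-4-benzyl-3-{(2R,3S)-3-[2-bromo-4,6-bis(methoxymethoxy)phenyl]-2-[5-(methoxymethoxy)-2,2-dimethyl-2H-chromen-8-yl]-3-[(trimethylsilyl)oxy]propanoyl}-1,3-oxazolidin-2-one | CC1(C)C=Cc2c(OCOC)ccc([C@H]([C@H](O[Si](C)(C)C)c3c(Br)cc(OCOC)cc3OCOC)C(=O)N3C(=O)OC[C@@H]3Cc3ccccc3)c2O1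
F5 | step 10 | (4S)-4-benzyl-3-{(2R,3S)-3-[2-bromo-4,6-bis(methoxymethoxy)phenyl]-3-hydroxy-2-[5-(methoxymethoxy)-2,2-dimethyl-2H-chromen-8-yl]propanoyl}-1,3-oxazolidin-2-one | CC1(C)C=Cc2c(OCOC)ccc([C@H]([C@H](O)c3c(Br)cc(OCOC)cc3OCOC)C(=O)N3C(=O)OC[C@@H]3Cc3ccccc3)c2O1
F6 | step 10 | (4S)-4-benzyl-3-{(2R,3S)-3-[2-bromo-4,6-bis(methoxymethoxy)phenyl]-3-{[tert-butyl(dimethyl)silyl]oxy}-2-[5-(methoxymethoxy)-2,2-dimethyl-2H-chromen-8-yl]propanoyl}-1,3-oxazolidin-2-one | CC1(C)C=Cc2c(OCOC)ccc([C@H]([C@H](O[Si](C)(C)C(C)(C)C)c3c(Br)cc(OCOC)cc3OCOC)C(=O)N3C(=O)OC[C@@H]3Cc3ccccc3)c2O1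
F7 | step 10 | (2S,3S)-3-[2-bromo-4,6-bis(methoxymethoxy)phenyl]-3-{[tert-butyl(dimethyl)silyl]oxy}-2-[5-(methoxymethoxy)-2,2-dimethyl-2H-chromen-8-yl]propan-1-ol | CC1(C)C=Cc2c(OCOC)ccc([C@H]([C@H](O[Si](C)(C)C(C)(C)C)c3c(Br)cc(OCOC)cc3OCOC)CO)c2O1
F8 | step 10 | tert-butyl({(3S,4S)-5,7-bis(methoxymethoxy)-3-[5-(methoxymethoxy)-2,2-dimethyl-2H-chromen-8-yl]-3,4-dihydro-2H-chromen-4-yl}oxy)dimethylsilane | CC1(C)C=Cc2c(OCOC)ccc([C@H]3COc4cc(OCOC)cc(OCOC)c4[C@H]3O[Si](C)(C)C(C)(C)C)c2O1
F9 | step 10 | (3S,4S)-5,7-bis(methoxymethoxy)-3-[5-(methoxymethoxy)-2,2-dimethyl-2H-chromen-8-yl]-3,4-dihydro-2H-chromen-4-ol | CC1(C)C=Cc2c(OCOC)ccc([C@H]3COc4cc(OCOC)cc(OCOC)c4[C@H]3O)c2O1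
F10 | step 12 | (1R,2S)-1-[2-bromo-4,6-bis(methoxymethoxy)phenyl]-2-[5-(methoxymethoxy)-2,2-dimethyl-2H-chromen-8-yl]propane-1,3-diol | CC1(C)C=Cc2c(OCOC)ccc([C@H]([C@@H](O)c3c(Br)cc(OCOC)cc3OCOC)CO)c2O1
F11 | step 12 | (1R,2S)-1-[2-bromo-4,6-bis(methoxymethoxy)phenyl]-1,3-bis{[tert-butyl(dimethyl)silyl]oxy}-2-[5-(methoxymethoxy)-2,2-dimethyl-2H-chromen-8-yl]propane | CC1(C)C=Cc2c(OCOC)ccc([C@H]([C@@H](O[Si](C)(C)C(C)(C)C)c3c(Br)cc(OCOC)cc3OCOC)CO[Si](C)(C)C(C)(C)C)c2O1
F12 | step 16 | (3S)-3-{2,2-dimethyl-5-[(triethylsilyl)oxy]-2H-chromen-8-yl}-5,7-bis[(triethylsilyl)oxy]-2,3-dihydro-4H-chromen-4-one | CC1(C)C=Cc2c(O[Si](CC)(CC)CC)ccc([C@H]3COc4cc(O[Si](CC)(CC)CC)cc(O[Si](CC)(CC)CC)c4C3=O)c2O1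
F13 | step 7 | methyl 2-[5-(methoxymethoxy)-4-(2-methylprop-1-en-1-yl)-2-phenyl-4H-1,3,2-benzodioxaborin-8-yl]acetate | COC(=O)Cc1ccc(OCOC)c2C(C=C(C)C)OB(c3ccccc3)Oc12
A1 | alternative 1 | 5-(methoxymethoxy)-2,2-dimethyl-8-[2-(triisopropylsilyloxy)ethyl]-2H-chromene | CC1(C)C=Cc2c(OCOC)ccc(CCO[Si](C(C)C)(C(C)C)C(C)C)c2O1
A2 | alternative 1 | 3-(methoxymethoxy)-6-[2-(triisopropylsilyloxy)ethyl]-2-(trimethylsilyl)phenyl trifluoromethanesulfonate | COCOc1ccc(CCO[Si](C(C)C)(C(C)C)C(C)C)c(OS(=O)(=O)C(F)(F)F)c1[Si](C)(C)C
A3 | alternative 1 | 3-methylbut-2-enal | CC(C)=CC=O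
A4 | alternative 2 | (3S)-7-{[tert-butyl(dimethyl)silyl]oxy}-3-(5-{[tert-butyl(dimethyl)silyl]oxy}-2,2-dimethyl-2H-chromen-8-yl)-5-methoxy-2,3-dihydro-4H-chromen-4-one | CC1(C)C=Cc2c(O[Si](C)(C)C(C)(C)C)ccc([C@H]3COc4cc(O[Si](C)(C)C(C)(C)C)cc(OC)c4C3=O)c2O1
A5 | alternative 2 | 1-(4-{[tert-butyl(dimethyl)silyl]oxy}-2,6-dimethoxyphenyl)-2-(5-{[tert-butyl(dimethyl)silyl]oxy}-2,2-dimethyl-2H-chromen-8-yl)-2-diazoethan-1-one | COc1cc(O[Si](C)(C)C(C)(C)C)cc(OC)c1C(=O)C(=[N+]=[N-])c1ccc(O[Si](C)(C)C(C)(C)C)c2C=CC(C)(C)Oc12
A6 | alternative 3 | rac-5,7-bis(methoxymethoxy)-3-[5-(methoxymethoxy)-2,2-dimethyl-2H-chromen-8-yl]-2,3-dihydro-4H-chromen-4-one | CC1(C)C=Cc2c(OCOC)ccc(C3COc4cc(OCOC)cc(OCOC)c4C3=O)c2O1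
A7 | alternative 3 | 3,5-bis(methoxymethoxy)-2-(trimethylsilyl)phenyl trifluoromethanesulfonate | COCOc1cc(OCOC)c([Si](C)(C)C)c(OS(=O)(=O)C(F)(F)F)c1
A8 | alternative 3 | 2-[5-(methoxymethoxy)-2,2-dimethyl-2H-chromen-8-yl]prop-2-enoic acid | C=C(C(=O)O)c1ccc(OCOC)c2C=CC(C)(C)Oc12
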